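**Assumption:** the SMILES decodes to the cis‑fused (5R,8S,9R,10S) isomer, i.e. 5‑epi‑ilimaquinone. Avarane numbering is used (decalin C1–C10, exocyclic CH2 on C4, methyls on C5, C8, C9, ArCH2 on C9). α is the face of H‑10, so the target is 5α‑Me, 10α‑H, 9α‑CH2Ar, 9β‑Me, 8β‑Me.

## Retrosynthetic overview

1. Hydroxy‑methoxy‑quinone ⇐ 2,3,5,6‑tetramethoxyaryl (CAN, then selective vinylogous‑ester hydrolysis); C4=CH2 ⇐ C4 ketone (Wittig).
2. 8β‑Me ⇐ C8 ketone (methylenation, hydrogenation); C9 quaternary centre ⇐ α′‑benzylation of a Δ6‑8‑enone with 2,3,5,6‑tetramethoxybenzyl bromide.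
3. Ring B (cis‑decalin, C5/C10) ⇐ Lewis‑acid Diels–Alder of (R)‑carvone (ring A, dienophile) with the 2‑silyloxydiene of ethyl vinyl ketone, anti to the isopropenyl group.
4. The isopropenyl group is a traceless control element, excised by ozonolytic hydrodealkenylation once C5/C10 are set.
5. Ring order: ring A bought (carvone) → ring B by [4+2] → quinone unveiled last.

## Route

**Step 1**
Reactants: 1, ethyl vinyl ketone
Product: 2, (Z)‑3‑(tert‑butyldimethylsilyloxy)penta‑1,3‑diene
Conditions: TBSOTf, Et3N, Et2O, −78 → 0 °C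
Reagents that add atoms: TBSOTf, CC(C)(C)[Si](C)(C)OS(=O)(=O)C(F)(F)F
Why: Soft enolisation (silyl triflate/amine) of the ethyl ketone gives the 2‑silyloxydiene; the Z enol ether places the methyl anti to the vinyl group so the diene can reach s‑cis.

**Step 2**
Reactants: 2; 3, (R)‑(−)‑carvone
Product: 4, cis‑fused adduct: 8‑(TBSO)‑2α‑isopropenyl‑5α,9‑dimethyl‑10α‑H‑decal‑7‑en‑4‑one (endo 9β‑Me epimer drawn; C9 is erased in step 8)
Conditions: EtAlCl2 (0.5 equiv), toluene, −20 °C → rt; Et3N/NaHCO3 quench
Reagents that add atoms: none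
Why: Lewis‑acid Diels–Alder; the nucleophilic enol‑ether terminus (C9) bonds to the enone β‑carbon (C10) and the diene adds suprafacially anti to the isopropenyl group, giving the cis ring fusion with 5‑Me and H‑10 both α.

**Step 3**
Reactants: 4
Product: 5, 2α‑isopropenyl‑5α,9‑dimethyl‑10α‑H‑cis‑decal‑6‑ene‑4,8‑dione
Conditions: Pd(OAc)2, O2, DMSO, 40 °C
Reagents that add atoms: none
Why: Saegusa–Ito oxidation of the regiodefined silyl enol ether; β‑hydride loss can only occur from C6, giving the Δ6‑8‑enone that later blocks C7.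

**Step 4**
Reactants: 5
Product: 6, 5α,9‑dimethyl‑10α‑H‑cis‑decal‑6‑ene‑4,8‑dione
Conditions: O3, MeOH, −78 °C (indicator end‑point); then PhSH, FeSO4·7H2O, −78 °C → rt
Reagents that add atoms: none (H from PhSH)
Why: Hydrodealkenylation: ozone selects the electron‑rich isopropenyl group over the enone, and Fe(II) reduction of the methoxy‑hydroperoxide triggers β‑scission to a C2 radical that is quenched by thiol; C5/C10 are untouched.

**Step 5**
Reactants: 6
Product: 7, 4‑(TBSO)‑5α,9‑dimethyl‑10α‑H‑cis‑decala‑3,6‑dien‑8‑one (C4 masked as its Δ3 silyl enol ether)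
Conditions: LDA (1.05 equiv), THF, −78 °C; TBSCl, HMPA, −78 → 0 °C
Reagents that add atoms: TBSCl, CC(C)(C)[Si](C)(C)Cl
Why: Kinetic enolisation takes the unhindered C3 methylene in preference to the tertiary C9–H; O‑silylation gives a planar, non‑enolisable mask for the C4 carbonyl.

**Step 6**
Reactants: 8, 1,2,4,5‑tetramethoxybenzene
Product: 9, (2,3,5,6‑tetramethoxyphenyl)methanol
Conditions: n‑BuLi, TMEDA, THF, 0 °C; (CH2O)n, → rt
Reagents that add atoms: formaldehyde (paraformaldehyde), C=O
Why: Directed ortho‑lithiation between two methoxy groups, then hydroxymethylation.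

**Step 7**
Reactants: 9
Product: 10, 2,3,5,6‑tetramethoxybenzyl bromide (used at once)
Conditions: PBr3, CH2Cl2, 0 °C
Reagents that add atoms: PBr3, BrP(Br)Br
Why: Standard conversion of a benzylic alcohol to the bromide.

**Step 8**
Reactants: 7; 10
Product: 11, 9α‑(2,3,5,6‑tetramethoxybenzyl)‑4‑(TBSO)‑5α,9β‑dimethyl‑10α‑H‑cis‑decala‑3,6‑dien‑8‑one
Conditions: LDA (1.2 equiv), THF, −78 °C; 10, HMPA, −78 → −20 °C
Reagents that add atoms: none
Why: α′‑Alkylation of the cross‑conjugated dienolate; C9–H is the only acidic proton, and the bromide is expected to attack the α‑face (syn to H‑10) because ring A (C4 pseudoaxial) covers the β‑face, setting 9α‑CH2Ar/9β‑Me.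

**Step 9**
Reactants: 11
Product: 12, 9α‑(tetramethoxybenzyl)‑5α,9β‑dimethyl‑8‑methylene‑10α‑H‑cis‑decal‑6‑en‑4‑one
Conditions: Ph3PCH3Br, KOtBu, toluene, 0 → 80 °C; aqueous work‑up; then TBAF, AcOH, THF, 0 °C
Reagents that add atoms: methylenetriphenylphosphorane, C=P(c1ccccc1)(c1ccccc1)c1ccccc1
Why: Wittig methylenation of the only free, non‑enolisable carbonyl (C8); fluoride then cleaves the silyl enol ether to return the C4 ketone.

**Step 10**
Reactants: 12
Product: 13, 9α‑(tetramethoxybenzyl)‑5α,8β,9β‑trimethyl‑10α‑H‑cis‑decal‑4‑one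
Conditions: H2 (1–3 atm), 10% Pd/C, EtOAc, rt
Reagents that add atoms: none
Why: Catalytic hydrogenation saturates the 1,3‑diene; H is expected to add to C8 from the α‑face, away from the axial 9β‑methyl, giving the equatorial 8β‑Me, while ketone and arene survive.

**Step 11**
Reactants: 13
Product: 14, 2,3,5,6‑tetramethoxyphenyl precursor with the 4(11)‑exocyclic alkene
Conditions: Ph3PCH3Br, KOtBu, toluene, 90 °C
Reagents that add atoms: methylenetriphenylphosphorane, C=P(c1ccccc1)(c1ccccc1)c1ccccc1
Why: Wittig methylenation of the hindered C4 ketone; no stereocentre is affected.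

**Step 12**
Reactants: 14
Product: 15, 2,5‑dimethoxy‑3‑alkyl‑1,4‑benzoquinone
Conditions: CAN, MeCN/H2O, 0 °C, 15 min
Reagents that add atoms: water, O
Why: Oxidative demethylation of a para‑dimethoxy pair; both para pairs of the symmetric arene give the same quinone, and the isolated alkene survives the short oxidation.

**Step 13**
Reactants: 15
Product: 16, target
Conditions: KOH, MeOH/H2O, rt; then cold 1 M HCl
Reagents that add atoms: water/hydroxide, O
Why: Addition–elimination at the vinylogous ester next to the alkyl group, whose methoxy is twisted out of conjugation and more electrophilic; the resulting vinylogous carboxylate resists a second hydrolysis.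

## Compound list

1 | ethyl vinyl ketone | C=CC(=O)CC | starting material
2 | (Z)‑3‑(TBSO)penta‑1,3‑diene | C/C=C(\O[Si](C)(C)C(C)(C)C)C=C | intermediate
3 | (R)‑(−)‑carvone | CC1=CC[C@H](CC1=O)C(C)=C | starting material
4 | Diels–Alder adduct (TBS enol ether) | O=C1C[C@H](C(C)=C)C[C@H]2[C@@H](C)C(O[Si](C)(C)C(C)(C)C)=CC[C@@]12C | intermediate
5 | isopropenyl ene‑dione | O=C1C[C@H](C(C)=C)C[C@H]2[C@@H](C)C(=O)C=C[C@@]12C | intermediate
6 | cis‑decal‑6‑ene‑4,8‑dione | O=C1CCC[C@H]2[C@@H](C)C(=O)C=C[C@@]12C | intermediate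
7 | C4 TBS enol ether enone | CC(C)(C)[Si](C)(C)OC1=CCC[C@H]2[C@@H](C)C(=O)C=C[C@@]12C | intermediate
8 | 1,2,4,5‑tetramethoxybenzene | COc1cc(OC)c(OC)cc1OC | starting material
9 | (2,3,5,6‑tetramethoxyphenyl)methanol | OCc1c(OC)c(OC)cc(OC)c1OC | intermediate
10 | 2,3,5,6‑tetramethoxybenzyl bromide | BrCc1c(OC)c(OC)cc(OC)c1OC | intermediate
11 | C9‑benzylated enone | CC(C)(C)[Si](C)(C)OC1=CCC[C@H]2[C@](C)(Cc3c(OC)c(OC)cc(OC)c3OC)C(=O)C=C[C@@]12C | intermediate
12 | 4‑keto 6,8(exo)‑diene | O=C1CCC[C@H]2[C@](C)(Cc3c(OC)c(OC)cc(OC)c3OC)C(=C)C=C[C@@]12C | intermediate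
13 | saturated C4 ketone (8β‑Me) | O=C1CCC[C@H]2[C@](C)(Cc3c(OC)c(OC)cc(OC)c3OC)[C@@H](C)CC[C@@]12C | intermediate
14 | 4‑methylene tetramethoxyarene | C=C1CCC[C@H]2[C@](C)(Cc3c(OC)c(OC)cc(OC)c3OC)[C@@H](C)CC[C@@]12C | intermediate
15 | 2,5‑dimethoxyquinone | C=C1CCC[C@H]2[C@](C)(CC3=C(OC)C(=O)C=C(OC)C3=O)[C@@H](C)CC[C@@]12C | intermediate
16 | 3‑{[(1R,2S,4aR,8aS)‑1,2,4a‑trimethyl‑5‑methylidene‑decahydronaphthalen‑1‑yl]methyl}‑2‑hydroxy‑5‑methoxy‑1,4‑benzoquinone | C=C1CCC[C@H]2[C@](C)(CC3=C(O)C(=O)C=C(OC)C3=O)[C@@H](C)CC[C@@]12C | target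

## Summary

Total steps: 13. Longest linear sequence: 11 (steps 1–5, 8–13; 10 from carvone).

Steps most likely to fail:

1. **Step 8, facial selectivity at C9.** The cis‑decalin dienolate is conformationally mobile and the α‑preference is a conformational argument, not a demonstrated result. Fallback: use 2‑(silyloxy)buta‑1,3‑diene in step 2 so C9 arrives unsubstituted, then alkylate C9 twice (ArCH2Br first, MeI last). The same facial preference then delivers the opposite C9 configuration.
2. **Step 10, C8 configuration from hydrogenation.** The face depends on which chair of ring B reacts. Fallback: put C8 under thermodynamic control. Reduce the enone conjugatively, homologate the C8 ketone to the 8‑carbaldehyde (MeOCH=PPh3, then H3O+), equilibrate to the equatorial 8β‑CHO and deoxygenate it to CH3 (dithiolane/Raney Ni).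
3. **Step 5, kinetic C3 versus C9 enolisation.** Competing deprotonation or transannular aldol would give mixtures. Fallback: protect C4 as the 1,3‑dioxolane (ethylene glycol, TsOH; the saturated ketone reacts in preference to the enone) and remove it with aqueous acid after step 10, accepting a possible loss of C9 selectivity from the sp3 ketal.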